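The ten-membered carbocycle (C1–C10) is opened at C5–C6, the bond joining the (E)-C4=C5 alkene to the lactone carbinol. One Nozaki–Hiyama–Kishi reaction closes this ring, forms C5–C6 and sets the C6 stereocentre. It exploits C6 being an allylic carbinol whose neighbours C7 (lactone arm C11–C12) and C8 (acyloxy) carry anti substituents, so that Felkin–Anh and 1,3-anti induction select the same aldehyde face. The precursor is an acyclic C6 aldehyde with malate-derived C7/C8 centres, a tert-butyl ester arm, a C8 silyl ether, the (E)-methyl enoate at C10=C1 and an (E)-alkenyl iodide at C5.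

Key step: step 13

Remark: ring carbons are numbered C1–C10 (C10 bears CO2Me, C4 the methyl, C6 the lactone oxygen, C8 the methacrylate), C11/C12 are the lactone carbons and C13 the exocyclic methylene; C8 is carried as a tert-butyldimethylsilyl (TBS) ether, C12 as a tert-butyl ester, and C9 is activated as a triflate for the phosphonate alkylation.

Step 1
Reactants: 1 4-pentyn-1-ol
Product: 3 (E)-5-iodo-4-methylpent-4-en-1-ol, via alkenylalane 2 (not isolated)
Conditions: AlMe3 (3 equiv), Cp2ZrCl2 (0.25 equiv), CH2Cl2, 0 °C → rt; then I2, THF, −30 → 0 °C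
Reagents that add atoms: trimethylaluminium, C[Al](C)C; iodine, II
Why: Negishi zirconium-catalysed carboalumination adds methyl and aluminium syn across the terminal alkyne with methyl on the internal carbon, and iodinolysis of the C–Al bond with retention should give the (E)-alkenyl iodide.

Step 2
Reactants: 3 (E)-5-iodo-4-methylpent-4-en-1-ol
Product: 4 (E)-5-iodo-4-methylpent-4-enal
Conditions: PhI(OAc)2 (1.1 equiv), TEMPO (0.1 equiv), CH2Cl2, rt
Reagents that add atoms: none
Why: TEMPO-catalysed oxidation with PhI(OAc)2 as terminal oxidant stops at the aldehyde and leaves the alkenyl iodide untouched.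

Step 3
Reactants: 5 dimethyl (S)-malate; 6 tert-butyl bromoacetate
Product: 8 3-tert-butyl 1,2-dimethyl (1S,2R)-1-hydroxypropane-1,2,3-tricarboxylate, via dilithium alkoxide enolate 7 (not isolated)
Conditions: LiN(SiMe3)2 (2.2 equiv), THF, −78 → −20 °C; then 6 (1.2 equiv), −78 → −15 °C
Reagents that add atoms: none
Why: Fráter–Seebach alkylation, in which the lithium-chelated alkoxide enolate 7 is attacked on the face away from the ester group of the carbinol carbon, so the new C7 centre should form anti to the C8 hydroxyl, whose configuration comes unchanged from (S)-malate.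

Step 4
Reactants: 8 3-tert-butyl 1,2-dimethyl (1S,2R)-1-hydroxypropane-1,2,3-tricarboxylate
Product: 9 4-tert-butyl 1-methyl (2R)-2-[(1S)-1,2-dihydroxyethyl]butanedioate
Conditions: BH3·SMe2 (1.05 equiv), NaBH4 (0.05 equiv), THF, 0 °C → rt; MeOH quench
Reagents that add atoms: none
Why: Hydroxyl-directed borane reduction (cyclic alkoxyborane, NaBH4 catalysis) reduces only the ester next to the free hydroxyl (C9) and leaves the C6 methyl ester and the tert-butyl ester; the diol is silylated without delay because it can lactonise.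

Step 5
Reactants: 9 4-tert-butyl 1-methyl (2R)-2-[(1S)-1,2-dihydroxyethyl]butanedioate
Product: 10 4-tert-butyl 1-methyl (2R)-2-[(1S)-1,2-bis(tert-butyldimethylsilyloxy)ethyl]butanedioate
Conditions: TBSOTf (2.5 equiv), 2,6-lutidine (4 equiv), CH2Cl2, −78 → 0 °C
Reagents that add atoms: tert-butyldimethylsilyl triflate, CC(C)(C)[Si](C)(C)OS(=O)(=O)C(F)(F)F
Why: Silyl triflate with a hindered pyridine base silylates the primary and the secondary hydroxyl at low temperature faster than it attacks the tert-butyl ester (standard silyl ether formation).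

Step 6
Reactants: 10 4-tert-butyl 1-methyl (2R)-2-[(1S)-1,2-bis(tert-butyldimethylsilyloxy)ethyl]butanedioate
Product: 11 tert-butyl (3S,4S)-4,5-bis(tert-butyldimethylsilyloxy)-3-(hydroxymethyl)pentanoate
Conditions: LiBH4 (2 equiv), MeOH (2 equiv), THF, 0 °C → rt
Reagents that add atoms: none
Why: Chemoselective borohydride reduction, since LiBH4 reduces methyl esters but not tert-butyl esters, so only the C6 carboxyl is taken to the primary alcohol.

Step 7
Reactants: 11 tert-butyl (3S,4S)-4,5-bis(tert-butyldimethylsilyloxy)-3-(hydroxymethyl)pentanoate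
Product: 12 tert-butyl (3S,4S)-3-(acetoxymethyl)-4,5-bis(tert-butyldimethylsilyloxy)pentanoate
Conditions: Ac2O, pyridine, DMAP (cat.), CH2Cl2, 0 °C → rt
Reagents that add atoms: acetic anhydride, CC(=O)OC(C)=O
Why: DMAP-catalysed acetylation caps the C6 hydroxyl as an electron-poor ester that cannot take part in the later sulfonate displacement at C9.

Step 8
Reactants: 12 tert-butyl (3S,4S)-3-(acetoxymethyl)-4,5-bis(tert-butyldimethylsilyloxy)pentanoate
Product: 13 tert-butyl (3S,4S)-3-(acetoxymethyl)-4-(tert-butyldimethylsilyloxy)-5-hydroxypentanoate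
Conditions: HF·pyridine, pyridine, THF, 0 °C
Reagents that add atoms: none
Why: Buffered fluoride desilylation discriminates sterically, cleaving the unhindered primary (C9) silyl ether well before the flanked secondary (C8) one.

Step 9
Reactants: 13 tert-butyl (3S,4S)-3-(acetoxymethyl)-4-(tert-butyldimethylsilyloxy)-5-hydroxypentanoate; 14 methyl 2-(diethoxyphosphoryl)acetate
Product: 17 tert-butyl (3S,4R)-3-(acetoxymethyl)-4-(tert-butyldimethylsilyloxy)-6-(diethoxyphosphoryl)-7-methoxy-7-oxoheptanoate (both epimers at the phosphonate carbon), via primary triflate 15 (not isolated), via sodium phosphonoacetate 16 (not isolated)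
Conditions: Tf2O (1.2 equiv), 2,6-lutidine, CH2Cl2, −78 °C; then 16 (3 equiv, from 14 and NaH in THF), −78 → 0 °C
Reagents that add atoms: none
Why: Alkylation of a phosphonoacetate carbanion by a primary alkyl triflate (SN2), chosen because the triflate should react at low temperature despite the β-silyloxy branch at C8; the new centre at C10 is destroyed in the next step.

Step 10
Reactants: 17 phosphonate from step 9; 4 (E)-5-iodo-4-methylpent-4-enal
Product: 19 tert-butyl (3S,4R,6E,10E)-3-(acetoxymethyl)-4-(tert-butyldimethylsilyloxy)-11-iodo-6-(methoxycarbonyl)-10-methylundeca-6,10-dienoate, via sodium phosphonate carbanion 18 (not isolated)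
Conditions: NaH (0.98 equiv), THF, 0 °C → rt; then 4 (1.3 equiv), 0 °C → rt
Reagents that add atoms: none
Why: Horner–Wadsworth–Emmons olefination, in which reversible addition and the more stable trans-oxaphosphetane should favour the (E)-ester with CO2Me trans to C2, any (Z)-isomer being removed by chromatography.

Step 11
Reactants: 19 acetate diene ester from step 10
Product: 20 tert-butyl (3S,4R,6E,10E)-4-(tert-butyldimethylsilyloxy)-3-(hydroxymethyl)-11-iodo-6-(methoxycarbonyl)-10-methylundeca-6,10-dienoate
Conditions: K2CO3 (0.3 equiv), MeOH, 0 °C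
Reagents that add atoms: none
Why: Carbonate-catalysed transesterification removes the primary acetate as methyl acetate, while the tert-butyl ester is too hindered to react and exchange at the methyl enoate is degenerate.

Step 12
Reactants: 20 primary alcohol from step 11
Product: 21 tert-butyl (3R,4R,6E,10E)-4-(tert-butyldimethylsilyloxy)-3-formyl-11-iodo-6-(methoxycarbonyl)-10-methylundeca-6,10-dienoate
Conditions: Dess–Martin periodinane (1.3 equiv), pyridine, CH2Cl2, 0 °C → rt
Reagents that add atoms: none
Why: Dess–Martin oxidation under pyridine buffering should give the β-silyloxy aldehyde without epimerising the adjacent C7 centre or eliminating the silyloxy group.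

Step 13
Reactants: 21 seco aldehyde with (E)-alkenyl iodide
Product: 23 methyl (1E,5E,7R,8S,9R)-8-(2-tert-butoxy-2-oxoethyl)-9-(tert-butyldimethylsilyloxy)-7-hydroxy-5-methylcyclodeca-1,5-diene-1-carboxylate (the C6 carbinol in the numbering of the remark), via alkenylchromium dichloride 22 (not isolated)
Conditions: CrCl2 (12 equiv), NiCl2 (0.2 equiv), degassed DMSO, rt, slow addition of 21 (final 0.003 M)
Reagents that add atoms: none
Why: Zerovalent nickel, formed from catalytic NiCl2 by divalent chromium, inserts into the C5–I bond and passes the alkenyl group to trivalent chromium with retention of the (E)-geometry, and the alkenylchromium 22 then adds to the C6 aldehyde. The closest known reaction is the intramolecular Nozaki–Hiyama–Kishi alkenyl iodide–aldehyde coupling, which has been used to close medium rings and macrocycles. The ten-membered ring closes by 10-exo-trig 1,2-addition of C5 to the C6 carbonyl under high dilution. The C6 stereocentre is controlled by the substrate: Felkin–Anh attack anti to the C8 branch and 1,3-anti induction from the β-silyloxy group (dipole-minimised arrangement) select the same face because the C7 and C8 substituents are anti, which should give the 6,7-syn, 6,8-anti (6R) carbinol. The step needs this facial selectivity without chelation, which the weakly coordinating OTBS group secures, and chemoselectivity for the aldehyde over both esters, which the low basicity and nucleophilicity of alkenylchromium reagents secures.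

Step 14
Reactants: 23 ten-membered allylic alcohol from step 13
Product: 24 methyl (3aS,4R,6E,10E,11aR)-4-(tert-butyldimethylsilyloxy)-10-methyl-2-oxo-2,3,3a,4,5,8,9,11a-octahydrocyclodeca[b]furan-6-carboxylate
Conditions: TsOH·H2O (0.2 equiv), CH2Cl2, rt
Reagents that add atoms: none
Why: Acid-catalysed intramolecular transesterification (γ-lactonisation), in which the C6 hydroxyl attacks the protonated tert-butyl ester 5-exo-trig and tert-butanol leaves; C6 keeps its configuration because its C–O bond is not broken, and the trans ring fusion follows from the 6,7-syn arrangement.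

Step 15
Reactants: 24 trans-fused lactone from step 14
Product: 28 methyl (3aS,4R,6E,10E,11aR)-4-(tert-butyldimethylsilyloxy)-10-methyl-3-methylidene-2-oxo-2,3,3a,4,5,8,9,11a-octahydrocyclodeca[b]furan-6-carboxylate, via lithium enolate 25 (not isolated), via Mannich base 26 (not isolated), via trimethylammonium iodide 27 (not isolated)
Conditions: LiN(SiMe3)2 (1.3 equiv), THF, −78 °C; Eschenmoser's salt (3 equiv), −78 → 0 °C; then MeI, MeOH, rt; then aq. NaHCO3, CH2Cl2, rt
Reagents that add atoms: Eschenmoser's salt (N,N-dimethylmethyleneiminium iodide), C=[N+](C)C.[I-]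
Why: Mannich aminomethylation of the lactone enolate, N-methylation and Hofmann-type β-elimination install the C13 methylene; deprotonation should occur at C11 because the only γ-hydrogens of the enoate (C2) lie trans to its carbonyl and are kinetically slow to remove.

Step 16
Reactants: 28 silyl-protected α-methylene lactone from step 15
Product: 29 methyl (3aR,4R,6E,10E,11aR)-4-hydroxy-10-methyl-3-methylidene-2-oxo-2,3,3a,4,5,8,9,11a-octahydrocyclodeca[b]furan-6-carboxylate
Conditions: HF·pyridine, pyridine, THF, 0 °C → rt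
Reagents that add atoms: none
Why: Fluoride-mediated desilylation under mildly acidic conditions spares both conjugate acceptors and avoids the base-induced shift of the lactone to the C8 oxygen.

Step 17
Reactants: 29 C8 alcohol from step 16
Product: 30 methyl (3aR,4R,6E,10E,11aR)-10-methyl-3-methylidene-4-(2-methylprop-2-enoyloxy)-2-oxo-2,3,3a,4,5,8,9,11a-octahydrocyclodeca[b]furan-6-carboxylate (CNP0317149.1)
Conditions: methacrylic anhydride (3 equiv), Et3N, DMAP (0.2 equiv), CH2Cl2, 0 °C → rt
Reagents that add atoms: methacrylic anhydride, CC(=C)C(=O)OC(=O)C(C)=C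
Why: DMAP-catalysed acyl transfer esterifies the secondary C8 hydroxyl with retention, since the C8–O bond is not broken.

Compound list
1 | 4-pentyn-1-ol | C#CCCCO | starting material
2 | dimethyl[(1E)-5-(dimethylalumanyloxy)-2-methylpent-1-en-1-yl]alumane (alkenylalane, not isolated) | C[Al](C)OCCC/C(C)=C/[Al](C)C | intermediate
3 | (E)-5-iodo-4-methylpent-4-en-1-ol | OCCC/C(C)=C/I | intermediate
4 | (E)-5-iodo-4-methylpent-4-enal | O=CCC/C(C)=C/I | intermediate
5 | dimethyl (S)-malate | COC(=O)C[C@H](O)C(=O)OC | starting material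
6 | tert-butyl bromoacetate | CC(C)(C)OC(=O)CBr | starting material
7 | dilithium alkoxide enolate of 5 (not isolated) | COC(=O)[CH-][C@H]([O-])C(=O)OC.[Li+].[Li+] | intermediate
8 | 3-tert-butyl 1,2-dimethyl (1S,2R)-1-hydroxypropane-1,2,3-tricarboxylate | COC(=O)[C@H](CC(=O)OC(C)(C)C)[C@H](O)C(=O)OC | intermediate
9 | 4-tert-butyl 1-methyl (2R)-2-[(1S)-1,2-dihydroxyethyl]butanedioate | COC(=O)[C@H](CC(=O)OC(C)(C)C)[C@H](O)CO | intermediate
10 | 4-tert-butyl 1-methyl (2R)-2-[(1S)-1,2-bis(tert-butyldimethylsilyloxy)ethyl]butanedioate | COC(=O)[C@H](CC(=O)OC(C)(C)C)[C@H](O[Si](C)(C)C(C)(C)C)CO[Si](C)(C)C(C)(C)C | intermediate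
11 | tert-butyl (3S,4S)-4,5-bis(tert-butyldimethylsilyloxy)-3-(hydroxymethyl)pentanoate | OC[C@H](CC(=O)OC(C)(C)C)[C@H](O[Si](C)(C)C(C)(C)C)CO[Si](C)(C)C(C)(C)C | intermediate
12 | tert-butyl (3S,4S)-3-(acetoxymethyl)-4,5-bis(tert-butyldimethylsilyloxy)pentanoate | CC(=O)OC[C@H](CC(=O)OC(C)(C)C)[C@H](O[Si](C)(C)C(C)(C)C)CO[Si](C)(C)C(C)(C)C | intermediate
13 | tert-butyl (3S,4S)-3-(acetoxymethyl)-4-(tert-butyldimethylsilyloxy)-5-hydroxypentanoate | CC(=O)OC[C@H](CC(=O)OC(C)(C)C)[C@H](O[Si](C)(C)C(C)(C)C)CO | intermediate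
14 | methyl 2-(diethoxyphosphoryl)acetate | CCOP(=O)(CC(=O)OC)OCC | starting material
15 | tert-butyl (3S,4S)-3-(acetoxymethyl)-4-(tert-butyldimethylsilyloxy)-5-(trifluoromethylsulfonyloxy)pentanoate (not isolated) | CC(=O)OC[C@H](CC(=O)OC(C)(C)C)[C@H](O[Si](C)(C)C(C)(C)C)COS(=O)(=O)C(F)(F)F | intermediate
16 | sodium salt of 14, phosphonoacetate carbanion (not isolated) | CCOP(=O)(OCC)[CH-]C(=O)OC.[Na+] | intermediate
17 | tert-butyl (3S,4R)-3-(acetoxymethyl)-4-(tert-butyldimethylsilyloxy)-6-(diethoxyphosphoryl)-7-methoxy-7-oxoheptanoate, both epimers at the phosphonate carbon | CC(=O)OC[C@H](CC(=O)OC(C)(C)C)[C@H](O[Si](C)(C)C(C)(C)C)CC(C(=O)OC)P(=O)(OCC)OCC | intermediate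
18 | sodium salt of 17, carbanion at the phosphonate carbon (not isolated) | CC(=O)OC[C@H](CC(=O)OC(C)(C)C)[C@H](O[Si](C)(C)C(C)(C)C)C[C-](C(=O)OC)P(=O)(OCC)OCC.[Na+] | intermediate
19 | tert-butyl (3S,4R,6E,10E)-3-(acetoxymethyl)-4-(tert-butyldimethylsilyloxy)-11-iodo-6-(methoxycarbonyl)-10-methylundeca-6,10-dienoate | CC(=O)OC[C@H](CC(=O)OC(C)(C)C)[C@H](O[Si](C)(C)C(C)(C)C)C/C(C(=O)OC)=C\CC/C(C)=C/I | intermediate
20 | tert-butyl (3S,4R,6E,10E)-4-(tert-butyldimethylsilyloxy)-3-(hydroxymethyl)-11-iodo-6-(methoxycarbonyl)-10-methylundeca-6,10-dienoate | OC[C@H](CC(=O)OC(C)(C)C)[C@H](O[Si](C)(C)C(C)(C)C)C/C(C(=O)OC)=C\CC/C(C)=C/I | intermediate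
21 | tert-butyl (3R,4R,6E,10E)-4-(tert-butyldimethylsilyloxy)-3-formyl-11-iodo-6-(methoxycarbonyl)-10-methylundeca-6,10-dienoate (key-step precursor) | O=C[C@H](CC(=O)OC(C)(C)C)[C@H](O[Si](C)(C)C(C)(C)C)C/C(C(=O)OC)=C\CC/C(C)=C/I | intermediate
22 | alkenylchromium dichloride of 21, CrCl2 in place of iodine at C5 (trivalent chromium, not isolated) | O=C[C@H](CC(=O)OC(C)(C)C)[C@H](O[Si](C)(C)C(C)(C)C)C/C(C(=O)OC)=C\CC/C(C)=C/[Cr](Cl)Cl | intermediate
23 | methyl (1E,5E,7R,8S,9R)-8-(2-tert-butoxy-2-oxoethyl)-9-(tert-butyldimethylsilyloxy)-7-hydroxy-5-methylcyclodeca-1,5-diene-1-carboxylate (key-step product) | O[C@@H]1/C=C(C)/CC/C=C(C(=O)OC)\C[C@@H](O[Si](C)(C)C(C)(C)C)[C@H]1CC(=O)OC(C)(C)C | intermediate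
24 | methyl (3aS,4R,6E,10E,11aR)-4-(tert-butyldimethylsilyloxy)-10-methyl-2-oxo-2,3,3a,4,5,8,9,11a-octahydrocyclodeca[b]furan-6-carboxylate | CC(C)(C)[Si](C)(C)O[C@@H]1C/C(C(=O)OC)=C\CC/C(C)=C/[C@H]2OC(=O)C[C@@H]21 | intermediate
25 | lithium enolate of 24, carbanion at C11 (not isolated) | CC(C)(C)[Si](C)(C)O[C@@H]1C/C(C(=O)OC)=C\CC/C(C)=C/[C@H]2OC(=O)[CH-][C@@H]21.[Li+] | intermediate
26 | 3-(dimethylaminomethyl) derivative of 24, Mannich base, either C11 epimer (not isolated) | CC(C)(C)[Si](C)(C)O[C@@H]1C/C(C(=O)OC)=C\CC/C(C)=C/[C@H]2OC(=O)C(CN(C)C)[C@@H]21 | intermediate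
27 | trimethylammonium iodide of 26 (not isolated) | CC(C)(C)[Si](C)(C)O[C@@H]1C/C(C(=O)OC)=C\CC/C(C)=C/[C@H]2OC(=O)C(C[N+](C)(C)C)[C@@H]21.[I-] | intermediate
28 | methyl (3aS,4R,6E,10E,11aR)-4-(tert-butyldimethylsilyloxy)-10-methyl-3-methylidene-2-oxo-2,3,3a,4,5,8,9,11a-octahydrocyclodeca[b]furan-6-carboxylate | CC(C)(C)[Si](C)(C)O[C@@H]1C/C(C(=O)OC)=C\CC/C(C)=C/[C@H]2OC(=O)C(=C)[C@@H]21 | intermediate
29 | methyl (3aR,4R,6E,10E,11aR)-4-hydroxy-10-methyl-3-methylidene-2-oxo-2,3,3a,4,5,8,9,11a-octahydrocyclodeca[b]furan-6-carboxylate | O[C@@H]1C/C(C(=O)OC)=C\CC/C(C)=C/[C@H]2OC(=O)C(=C)[C@@H]21 | intermediate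
30 | methyl (3aR,4R,6E,10E,11aR)-10-methyl-3-methylidene-4-(2-methylprop-2-enoyloxy)-2-oxo-2,3,3a,4,5,8,9,11a-octahydrocyclodeca[b]furan-6-carboxylate (CNP0317149.1) | C=C(C)C(=O)O[C@@H]1C/C(C(=O)OC)=C\CC/C(C)=C/[C@H]2OC(=O)C(=C)[C@@H]21 | target

Total steps: 17. Longest linear sequence: 15 steps (steps 3–17, from dimethyl (S)-malate); steps 1–2 make the aldehyde partner.

Steps most likely to fail

Step 13 (ring closure). The geometric demands of the ten-membered transition state may override the acyclic Felkin–Anh/1,3-anti preference, so that C5 adds to the other face of the aldehyde; intermolecular coupling also competes unless dilution is kept high. Fallback: the wrong epimer is corrected by inversion during lactone formation instead of being discarded. Setting out from 21, the same coupling is run and the C6-epimeric macrocyclic alcohol F1 is taken on. Its tert-butyl ester is cleaved without protic acid (TMSOTf, 2,6-lutidine, CH2Cl2, 0 °C; mild K2CO3/MeOH work-up) to the C6-epimeric hydroxy acid F2, which is used at once. Mitsunobu lactonisation (PPh3, DIAD, THF, 0 °C, high dilution) then displaces the activated C6 oxygen by the carboxylate with inversion, which brings the route back at lactone 24.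

Step 9 (C9–C10 bond). The triflate 15 may be consumed before C–C bond formation, either by participation of the tert-butyl ester carbonyl or by O-alkylation of the ambident phosphonate anion. Fallback: from alcohol 13 the isolable primary iodide F3 is prepared (I2, PPh3, imidazole, CH2Cl2, 0 °C) and heated with the sodium phosphonoacetate 16 in DMF at 60 °C. The softer, non-ionising leaving group should enforce C-alkylation in a slow thermal displacement, and the sequence rejoins the route at phosphonate 17.

Step 10 (alkene geometry). The bulky α-substituent of the phosphonate may level the two oxaphosphetane pathways and erode the (E)-selectivity needed at C10=C1. Fallback: a stabilised α-substituted phosphorus ylide, whose Wittig reactions are reliably (E)-selective. From alcohol 13, the triflate 15 is made as in step 9 and used to alkylate methyl (triphenylphosphoranylidene)acetate (CH2Cl2, −78 °C → rt), giving the phosphonium triflate F4. Aqueous NaOH converts it into the α-substituted ylide F5, and Wittig reaction with aldehyde 4 (toluene, 90 °C) brings the route back at diene ester 19.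

Further compounds
F1 | step 13 | methyl (1E,5E,7S,8S,9R)-8-(2-tert-butoxy-2-oxoethyl)-9-(tert-butyldimethylsilyloxy)-7-hydroxy-5-methylcyclodeca-1,5-diene-1-carboxylate (C6 epimer of 23) | O[C@H]1/C=C(C)/CC/C=C(C(=O)OC)\C[C@@H](O[Si](C)(C)C(C)(C)C)[C@H]1CC(=O)OC(C)(C)C
F2 | step 13 | carboxylic acid of F1 (tert-butyl ester cleaved, C6-epimeric hydroxy acid) | O[C@H]1/C=C(C)/CC/C=C(C(=O)OC)\C[C@@H](O[Si](C)(C)C(C)(C)C)[C@H]1CC(=O)O
F3 | step 9 | tert-butyl (3S,4S)-3-(acetoxymethyl)-4-(tert-butyldimethylsilyloxy)-5-iodopentanoate | CC(=O)OC[C@H](CC(=O)OC(C)(C)C)[C@H](O[Si](C)(C)C(C)(C)C)CI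
F4 | step 10 | phosphonium triflate from 15 and methyl (triphenylphosphoranylidene)acetate | CC(=O)OC[C@H](CC(=O)OC(C)(C)C)[C@H](O[Si](C)(C)C(C)(C)C)CC(C(=O)OC)[P+](c1ccccc1)(c1ccccc1)c1ccccc1.[O-]S(=O)(=O)C(F)(F)F
F5 | step 10 | α-substituted stabilised ylide from F4 | CC(=O)OC[C@H](CC(=O)OC(C)(C)C)[C@H](O[Si](C)(C)C(C)(C)C)CC(C(=O)OC)=P(c1ccccc1)(c1ccccc1)c1ccccc1
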